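## The problem

The target is 2-[(3S,5R)-3,5-dimethyl-5-[(2R,5E,9E)-2-methyl-10-phenyldeca-5,9-dien-1-yl]-1,2-dioxolan-3-yl]acetic acid. It is numbered here along its longest chain: C1 is the carboxyl carbon, C2 the exocyclic methylene, and C3 and C5 the ring carbons, joined by C4 and by the peroxide O2–O1 (O2 on C3, O1 on C5). C7 is the methyl-bearing chain carbon, C10=C11 and C14=C15 are the two E alkenes, and C15 carries the phenyl ring.

The single ring is a 1,2-dioxolane in which both oxygen-bearing carbons are fully substituted. Neither peroxide C–O bond can therefore come from a simple displacement at a secondary carbon, and once the ring exists there is no hydrogen on C3 or C5 through which a wrong configuration could be corrected.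

Three stereocentres must be set, and they barely influence one another. C7 is an isolated methyl branch that is best bought. C5 lies across a methylene from C7 and receives no useful induction, so it needs reagent control or a stereospecific transfer. C3 sees C5 only through the small difference between a methyl group and a CH2R arm on a five-membered ring.

The O–O bond excludes hydrogenation, dissolving metals, low-valent metal reductants and hard carbanions late in the route. The acid arm is β to O2, so an enolate at C2 can expel the peroxide. The styrene and the C10=C11 alkene exclude ozone, peracids and strongly ionising acid from the moment they are present.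

The feature that opens the key step is the substitution of C3: it carries O2, a methyl group and the CH2–CO2H arm. Read backwards, C3 and C2 are the two carbons of a methallyl alkene whose internal carbon can accept a peroxide oxygen held on C5 at five-ring distance, and C1, at the carbonyl oxidation level, can arrive as carbon monoxide. Because C3 is quaternary, a metal placed on C2 in such an oxymetalation has no β-hydrogen and can wait for the carbonylation.

## Retrosynthesis

**Acid 30 to methyl ester 29.** Only the acid O–H is changed. The ester is the better product of the ring-forming step because an acylpalladium species is cleaved cleanly by an alcohol and because the ester can be separated from its C3 epimer on silica. The forward step must hydrolyse an ester whose α-carbon is β to a peroxide oxygen without deprotonating that carbon.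

**Ester 29 to hydroperoxide 26, carbon monoxide 27 and methanol 28.** Two bonds are cut, O2–C3 and C2–C1, and the ring is opened. The neighbouring cuts are less attractive. Cutting O1–C5 would need a hydroperoxide on C3 beside the ester arm and an electrophilic C5. Cutting the ring C–C bonds leads to annulations that create C3 and C5 together without absolute control. The chosen cut leaves an acyclic molecule in which only C5 and C7 are stereogenic, takes C1 from the cheapest one-carbon source and stores C2=C3 as an unreactive 1,1-disubstituted alkene. The forward reaction must be 5-exo and Markovnikov, must discriminate the two alkene faces, must prefer this alkene over the two in the side chain, and must carbonylate faster than it reverts.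

**Hydroperoxide 26 to peroxyketal 25 and ketone 24.** The hydroperoxide O–H is masked as a 2-methoxyprop-2-yl peroxyketal, and the C3=C2 double bond is cut back to the methyl ketone (Wittig methylenation forward). The alkene cannot be carried further back, because the reaction that installs the peroxide leaves an oxygen on C3. The ketone is also the point from which a known ring closure can be reached if the key step fails. The forward methylenation must add to a β-peroxy ketone without enolising it.

**Ketone 24 to hydroperoxy alcohol 20, through 23, 22 and 21.** The C3–CH3 bond is cut (methyl Grignard addition to aldehyde 22, then oxidation of carbinol 23), and the aldehyde is traced to primary alcohol 21 and the free hydroperoxide 20. A methyl-substituted oxetane would deliver the secondary carbinol directly, but it would need a second controlled carbinol centre and a more hindered ring closure. Three conventional steps are the lesser cost. The forward sequence needs chemoselective ketalisation of OOH beside OH and an organometallic addition that leaves the peroxyketal alone.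

**Hydroperoxy alcohol 20 to oxetane 19.** The C5–O1 bond is cut. Invertive perhydrolysis of a 2,2-disubstituted oxetane is the one established way to make a tertiary alkyl hydroperoxide stereospecifically. Radical hydroperoxidation of a 1,1-disubstituted alkene or ionisation of a tertiary alcohol would give both C5 epimers. The cut turns the peroxide problem into that of a tertiary alcohol stereocentre, and the oxetane oxygen ends up on C3, exactly where the carbonyl group of 24 is needed. The forward step must attack the tertiary carbon with inversion and without interference from the chain alkenes.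

**Oxetane 19 to aldehyde 17 and sulfone 8.** The C10=C11 double bond is cut (Julia–Kocienski olefination). The union is placed here for three reasons:
- Every later intermediate carries a peroxide that should not meet a metalated sulfone.
- The chain alkenes would not survive the ozonolysis that unveils C10, so the union cannot come earlier.
- The trisubstituted alkene that C10 replaces is a six-ring π-nucleophile toward C5 and must be gone before the oxetane is activated.

The cut divides the molecule into a C3–C10 piece holding both stereocentres and an achiral C11–C15 phenyl piece. The forward step needs high E selectivity.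

**Aldehyde 17 to allylic alcohol 12, through 16, 14 and 13.** C10=O is traced to the isopropylidene terminus of oxetane 16 (ozonolysis). The oxetane O–C3 bond goes back to diol 14 (Williamson closure through the primary sulfonate), the C4–H bond to epoxy alcohol 13 (hydride opening), and the epoxide to the E allylic alcohol 12 (Sharpless epoxidation). This is the standard route to a tertiary carbinol of defined configuration, and it sets C5 by the choice of tartrate, independently of C7. Forward, the epoxidation must ignore the remote trisubstituted alkene, the hydride must go to C4, and the ring closure must not touch the tertiary C–O bond.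

**Allylic alcohol 12 to alkyne 10 and (R)-citronellal 9.** The C5–CH3 and C4–C3 bonds are cut together (methylalumination of the alkyne, then hydroxymethylation), and the alkyne carbon C4 is removed (Ohira–Bestmann homologation backwards). Compared with a methyl ketone, Horner–Wadsworth–Emmons and reduction sequence, this gives the E geometry without an isomer mixture and in two steps. Compound 9 supplies C5 to C10, the C7 methyl stereocentre in the right sense and a latent C10 aldehyde.

**Sulfone 8 to sulfide 7, alcohol 5 and thiol 6; alcohol 5 to ester 4, tert-butyl acetate 1 and cinnamyl bromide 2.** The S–O bonds and the C11–S bond are cut, then the C12–C13 bond (enolate alkylation). The E styrene is bought with 2, so this branch has no geometric problem.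

## Roads not taken

**Alternative 1:** The ring is cut at O1–C5 and C3–C4, so that a small C1–C3 peroxycarbenium unit is annulated onto a chain alkene.
- *Forward key step:* SnCl4 would ionise the silylperoxy ketal 3-methoxy-3-[(triethylsilyl)peroxy]butyl benzoate A2. The cation would add at the CH2 terminus of the chain alkene tert-butyl{[(4R)-4,6-dimethylhept-6-en-1-yl]oxy}diphenylsilane A3. The tertiary C5 cation would be closed by the silylated peroxide oxygen to give 2-[(3R,5R)-5-[(2R)-5-{[tert-butyl(diphenyl)silyl]oxy}-2-methylpentyl]-3,5-dimethyl-1,2-dioxolan-3-yl]ethyl benzoate A1 together with its stereoisomers.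
- *Merits:* annulation of peroxycarbenium ions with 1,1-disubstituted alkenes is an established reaction type, both partners are a few steps from simple materials, and the dioxolane appears in one convergent operation. In step count and in precedent for its key step this road is better than the chosen one.
- *Weak points:* both ring stereocentres arise in the annulation from achiral reacting termini, C7 is too remote to bias C5, and the cis/trans preference is small when each ring carbon carries a methyl group and a methylene arm, so A1 would be one of four isomers. C1 must then be raised from the protected alcohol to the acid in three operations. The diene must be attached at the end by desilylation, oxidation and a base-mediated olefination on the peroxide.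
- *Comparison:* the chosen plan pays with a longer linear sequence and an untested key step. Against that it offers a stereospecific origin for C5, a catalyst-addressable C3, C1 at the correct oxidation level from the start, and a one-step end game.

**Alternative 2:** The ring is cut at O1–C5 and O2–C3, and both oxygens come from H2O2.
- *Forward key step:* aqueous H2O2 would add to C5 of the iminium ion formed from the enone (3E,6R,9E,13E)-4,6-dimethyl-14-phenyltetradeca-3,9,13-trien-2-one A4 and a cinchona-derived primary amine salt. The β-hydroperoxy ketone would close to the peroxyhemiketal (3RS,5R)-3,5-dimethyl-5-[(2R,5E,9E)-2-methyl-10-phenyldeca-5,9-dien-1-yl]-1,2-dioxolan-3-ol A5.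
- *Merits:* C5 would be set catalytically in one step from an enone only a few steps from 9, and no peroxide protecting group is needed. If it worked it would reach the ring in roughly half the steps of the chosen plan, a clear advantage.
- *Weak points:* this hydroperoxidation is established for enones with one β-substituent. A β,β-disubstituted enone forms its iminium ion slowly, the addition that creates a fully substituted C–O centre is reversible, E/Z scrambling through the dienamine erodes face selectivity, and epoxide formation competes. The key step is therefore as untested as the one chosen here. C3 remains a hemiketal, and the acetate arm must still be introduced by a Lewis acid substitution under substrate control only.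
- *Comparison:* A5 is the same compound as F1 of the fallback below, so the two plans meet there. The chosen plan rests C5 on a stereospecific, precedented transfer and spends its one untested step on forming C3 and the C2–C1 bond together.

**Alternative 3:** The ring is cut at C4–C5 and O2–C3: a chain-derived C5 peroxycarbenium ion is annulated with an alkene that already carries the ester.
- *Forward key step:* SnCl4 would ionise the silylperoxy ketal tert-butyl{[(4R)-6-methoxy-4-methyl-6-[(triethylsilyl)peroxy]heptyl]oxy}diphenylsilane A7. Methyl 3-methylbut-3-enoate A8 would attack the cation through its CH2 terminus. The tertiary C3 cation would be closed by the silylated peroxide oxygen to give methyl 2-[(3S,5R)-5-[(2R)-5-{[tert-butyl(diphenyl)silyl]oxy}-2-methylpentyl]-3,5-dimethyl-1,2-dioxolan-3-yl]acetate A6 and its stereoisomers.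
- *Merits:* this is the most convergent of the routes, the acetate arm arrives at the correct oxidation level just as in the chosen plan, and the reaction type is known.
- *Weak points:* A8 is a poor π-nucleophile, because the cation it forms is β to an ester carbonyl, and it can drift into conjugation under the Lewis acid. The facial choice at the planar C5 cation is governed only by the remote C7 centre, and the C3/C5 relationship only by a methyl-versus-methylene difference, so four isomers are again expected. The side chain must be completed after the peroxide exists, by a base-mediated olefination next to a β-peroxy ester.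
- *Comparison:* on step count this road beats the chosen plan. The chosen plan answers with absolute control at C5, a single C3 issue in place of a four-isomer mixture, and a diene that is in place before any peroxide is made.

Key step: step 19

Assumption: commercial (R)-citronellal of high enantiomeric purity is used, so that 12 is essentially one enantiomer before the Sharpless step; any minor enantiomer would surface later as a diastereomer and be removed together with C3 or C5 epimers.

## Route

Step 1
Reactants: 1 tert-butyl acetate; 2 cinnamyl bromide, [(1E)-3-bromoprop-1-en-1-yl]benzene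
Product: 4 tert-butyl (4E)-5-phenylpent-4-enoate, via lithium enolate 3 (not isolated)
Conditions: LiN(iPr)2, THF, −78 °C; then 2, −78 → 0 °C
Reagents that add atoms: none
Why: Alkylation of a lithium ester enolate at a primary allylic bromide (SN2 at the α-carbon); the tert-butyl ester resists Claisen self-condensation, and the E styrene geometry comes unchanged from 2.

Step 2
Reactants: 4 tert-butyl (4E)-5-phenylpent-4-enoate
Product: 5 (4E)-5-phenylpent-4-en-1-ol
Conditions: LiAlH4, Et2O, 0 °C → rt
Reagents that add atoms: none
Why: LiAlH4 reduction of the ester to the primary alcohol; the styrene is not conjugated to the carbonyl group and is not reduced.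

Step 3
Reactants: 5 (4E)-5-phenylpent-4-en-1-ol; 6 1-phenyl-1H-tetrazole-5-thiol
Product: 7 1-phenyl-5-{[(4E)-5-phenylpent-4-en-1-yl]sulfanyl}-1H-tetrazole
Conditions: PPh3, diisopropyl azodicarboxylate, THF, 0 °C → rt
Reagents that add atoms: none
Why: Mitsunobu thioetherification of a primary alcohol by the acidic tetrazole thiol, the standard entry to Julia–Kocienski sulfides.

Step 4
Reactants: 7 1-phenyl-5-{[(4E)-5-phenylpent-4-en-1-yl]sulfanyl}-1H-tetrazole
Product: 8 1-phenyl-5-{[(4E)-5-phenylpent-4-en-1-yl]sulfonyl}-1H-tetrazole
Conditions: (NH4)6Mo7O24·4H2O (cat.), 30% aq. H2O2, EtOH, 0 °C → rt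
Reagents that add atoms: hydrogen peroxide, OO
Why: Molybdate-catalysed oxidation of the sulfide to the sulfone; the peroxomolybdate is selective for sulfur and should leave the 1,2-disubstituted styrene alone, which a peracid would not.

Step 5
Reactants: 9 (R)-citronellal, (3R)-3,7-dimethyloct-6-enal
Product: 10 (4R)-4,8-dimethylnon-7-en-1-yne
Conditions: dimethyl (1-diazo-2-oxopropyl)phosphonate, K2CO3, MeOH, 0 °C → rt
Reagents that add atoms: dimethyl (1-diazo-2-oxopropyl)phosphonate, CC(=O)C(=[N+]=[N-])P(=O)(OC)OC
Why: Ohira–Bestmann (Seyferth–Gilbert) homologation of the aldehyde to the terminal alkyne under mild carbonate conditions; the stereocentre is β to the carbonyl group and cannot epimerise.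

Step 6
Reactants: 10 (4R)-4,8-dimethylnon-7-en-1-yne
Product: 12 (2E,5R)-3,5,9-trimethyldeca-2,8-dien-1-ol, via alkenylalane 11 (not isolated)
Conditions: AlMe3, (C5H5)2ZrCl2 (cat.), CH2Cl2, 0 °C → rt; then (CH2O)n, THF, 0 °C → rt
Reagents that add atoms: trimethylaluminium, C[Al](C)C; formaldehyde (as paraformaldehyde), C=O
Why: Zirconium-catalysed carboalumination (Negishi): methyl and aluminium add syn across the terminal alkyne with aluminium at the terminus, and the alkenyl–aluminium bond is hydroxymethylated with retention, which fixes the 2E geometry; the trisubstituted alkene does not react.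

Step 7
Reactants: 12 (2E,5R)-3,5,9-trimethyldeca-2,8-dien-1-ol
Product: 13 [(2S,3S)-3-[(2R)-2,6-dimethylhept-5-en-1-yl]-3-methyloxiran-2-yl]methanol
Conditions: Ti(OiPr)4 (cat.), L-(+)-diisopropyl tartrate, t-BuOOH, 4 Å molecular sieves, CH2Cl2, −20 °C
Reagents that add atoms: tert-butyl hydroperoxide, CC(C)(C)OO
Why: Sharpless asymmetric epoxidation; with the L-(+)-tartrate the oxygen is delivered to the face that gives the (2S,3S)-epoxide, as for geraniol, under reagent control that overrides the remote methyl centre, and only the allylic alcohol alkene is epoxidised.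

Step 8
Reactants: 13 [(2S,3S)-3-[(2R)-2,6-dimethylhept-5-en-1-yl]-3-methyloxiran-2-yl]methanol
Product: 14 (3S,5R)-3,5,9-trimethyldec-8-ene-1,3-diol
Conditions: NaAlH2(OCH2CH2OCH3)2, THF, 0 °C
Reagents that add atoms: none
Why: Reductive opening of a 2,3-epoxy alcohol: the aluminium alkoxide delivers hydride intramolecularly to C2 and gives the 1,3-diol; the C3–O bond is not broken, so the tertiary carbinol keeps its configuration (3S).

Step 9
Reactants: 14 (3S,5R)-3,5,9-trimethyldec-8-ene-1,3-diol
Product: 16 (2S)-2-[(2R)-2,6-dimethylhept-5-en-1-yl]-2-methyloxetane, via primary tosylate 15 (not isolated)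
Conditions: n-BuLi (1 equiv), THF, 0 °C; TsCl (1 equiv); then n-BuLi (1 equiv), 0 → 60 °C
Reagents that add atoms: none
Why: Intramolecular Williamson etherification: the less hindered primary alkoxide is sulfonylated first and the tertiary alkoxide then closes the oxetane by 4-exo-tet displacement at the primary carbon; no bond to the stereocentre is broken, so the (2S)-oxetane results.

Step 10
Reactants: 16 (2S)-2-[(2R)-2,6-dimethylhept-5-en-1-yl]-2-methyloxetane
Product: 17 (4R)-4-methyl-5-[(2S)-2-methyloxetan-2-yl]pentanal
Conditions: O3, CH2Cl2, −78 °C; then Me2S, −78 °C → rt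
Reagents that add atoms: ozone, [O-][O+]=O
Why: Ozonolysis with reductive work-up cleaves the only alkene to the aldehyde and leaves the oxetane alone; it is done here because ozone cannot be used once the diene is in place and because the trisubstituted alkene would otherwise attack C5 in a six-ring cation–olefin closure when the oxetane is activated in step 12.

Step 11
Reactants: 8 1-phenyl-5-{[(4E)-5-phenylpent-4-en-1-yl]sulfonyl}-1H-tetrazole; 17 (4R)-4-methyl-5-[(2S)-2-methyloxetan-2-yl]pentanal
Product: 19 (2S)-2-methyl-2-[(2R,5E,9E)-2-methyl-10-phenyldeca-5,9-dien-1-yl]oxetane, via potassium sulfonyl carbanion 18 (not isolated)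
Conditions: 8, KN(SiMe3)2, DME, −60 °C; then 17, −60 °C → rt
Reagents that add atoms: none
Why: Julia–Kocienski olefination: the metalated tetrazolyl sulfone adds to the unbranched aldehyde and the adduct undergoes Smiles rearrangement and anti elimination; the potassium counter-ion in DME favours the E alkene, the oxetane is inert to the base, and any minor Z isomer can be removed on silver nitrate-impregnated silica at this robust stage.

Step 12
Reactants: 19 (2S)-2-methyl-2-[(2R,5E,9E)-2-methyl-10-phenyldeca-5,9-dien-1-yl]oxetane
Product: 20 (3R,5R,8E,12E)-3-hydroperoxy-3,5-dimethyl-13-phenyltrideca-8,12-dien-1-ol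
Conditions: H2O2 (anhydrous, in Et2O, 10 equiv), Me3SiOTf (0.2 equiv), Et2O, −78 → −20 °C
Reagents that add atoms: hydrogen peroxide, OO
Why: Lewis acid-promoted perhydrolysis of a 2,2-disubstituted oxetane: hydrogen peroxide attacks the activated tertiary carbon from the side opposite to the ring oxygen, so the (2S)-oxetane gives the (3R)-hydroperoxide (C5 of the target) with inversion; the large excess of H2O2 at low temperature suppresses attack by the product and free-cation formation, the 1,2-disubstituted C10=C11 alkene is a far weaker π-nucleophile than the trisubstituted one it replaced, and any C3 epimer of 20 is a diastereomer that can be removed later.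

Step 13
Reactants: 20 (3R,5R,8E,12E)-3-hydroperoxy-3,5-dimethyl-13-phenyltrideca-8,12-dien-1-ol
Product: 21 (3R,5R,8E,12E)-3-[(2-methoxypropan-2-yl)peroxy]-3,5-dimethyl-13-phenyltrideca-8,12-dien-1-ol
Conditions: 2-methoxypropene (1.3 equiv), pyridinium p-toluenesulfonate (cat.), CH2Cl2, 0 °C
Reagents that add atoms: 2-methoxypropene, COC(C)=C
Why: Acid-catalysed addition to the enol ether gives the 2-methoxyprop-2-yl peroxyketal; the hydroperoxide is the more acidic and, through the α-effect, the more nucleophilic hydroxyl and is ketalised ahead of the primary alcohol with a small excess of reagent.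

Step 14
Reactants: 21 (3R,5R,8E,12E)-3-[(2-methoxypropan-2-yl)peroxy]-3,5-dimethyl-13-phenyltrideca-8,12-dien-1-ol
Product: 22 (3R,5R,8E,12E)-3-[(2-methoxypropan-2-yl)peroxy]-3,5-dimethyl-13-phenyltrideca-8,12-dienal
Conditions: Dess–Martin periodinane, pyridine, CH2Cl2, 0 °C → rt
Reagents that add atoms: none
Why: Dess–Martin oxidation of the primary alcohol under buffered, anhydrous conditions that spare the acid-labile peroxyketal and the alkenes; the β-peroxy aldehyde is used without chromatography to avoid β-elimination.

Step 15
Reactants: 22 (3R,5R,8E,12E)-3-[(2-methoxypropan-2-yl)peroxy]-3,5-dimethyl-13-phenyltrideca-8,12-dienal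
Product: 23 (2RS,4R,6R,9E,13E)-4-[(2-methoxypropan-2-yl)peroxy]-4,6-dimethyl-14-phenyltetradeca-9,13-dien-2-ol
Conditions: MeMgBr, Et2O, −78 °C
Reagents that add atoms: methylmagnesium bromide, C[Mg]Br
Why: Grignard addition to the aldehyde at −78 °C, expected to be far faster than attack on the hindered di-tertiary peroxide or deprotonation α to the aldehyde; both epimers of the new carbinol centre are used, since it is oxidised in the next step.

Step 16
Reactants: 23 (2RS,4R,6R,9E,13E)-4-[(2-methoxypropan-2-yl)peroxy]-4,6-dimethyl-14-phenyltetradeca-9,13-dien-2-ol
Product: 24 (4R,6R,9E,13E)-4-[(2-methoxypropan-2-yl)peroxy]-4,6-dimethyl-14-phenyltetradeca-9,13-dien-2-one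
Conditions: Dess–Martin periodinane, pyridine, CH2Cl2, 0 °C → rt
Reagents that add atoms: none
Why: Dess–Martin oxidation of the secondary alcohol to the methyl ketone, again buffered with pyridine; the uncontrolled carbinol centre from step 15 disappears.

Step 17
Reactants: 24 (4R,6R,9E,13E)-4-[(2-methoxypropan-2-yl)peroxy]-4,6-dimethyl-14-phenyltetradeca-9,13-dien-2-one
Product: 25 (4R,6R,9E,13E)-4-[(2-methoxypropan-2-yl)peroxy]-2,4,6-trimethyl-14-phenyltetradeca-1,9,13-triene
Conditions: Ph3PCH3Br, KN(SiMe3)2, THF, 0 °C; then 24, −78 → 0 °C
Reagents that add atoms: methyltriphenylphosphonium bromide, C[P+](c1ccccc1)(c1ccccc1)c1ccccc1.[Br-]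
Why: Wittig methylenation of the methyl ketone with a lithium-free ylide at low temperature; the unstabilised ylide should add to the unhindered ketone faster than it enolises it, and the peroxide carbon carries no hydrogen that a base could remove.

Step 18
Reactants: 25 (4R,6R,9E,13E)-4-[(2-methoxypropan-2-yl)peroxy]-2,4,6-trimethyl-14-phenyltetradeca-1,9,13-triene
Product: 26 (4R,6R,9E,13E)-4-hydroperoxy-2,4,6-trimethyl-14-phenyltetradeca-1,9,13-triene
Conditions: AcOH/THF/H2O (3:1:1), rt
Reagents that add atoms: none
Why: Hydrolysis of the mixed peroxyketal in aqueous acetic acid frees the tertiary hydroperoxide; the acid is too weak to protonate the 1,1-disubstituted alkene, so no acid-catalysed cyclisation competes.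

Step 19
Reactants: 26 (4R,6R,9E,13E)-4-hydroperoxy-2,4,6-trimethyl-14-phenyltetradeca-1,9,13-triene; 27 carbon monoxide; 28 methanol
Product: 29 methyl 2-[(3S,5R)-3,5-dimethyl-5-[(2R,5E,9E)-2-methyl-10-phenyldeca-5,9-dien-1-yl]-1,2-dioxolan-3-yl]acetate
Conditions: Pd(OCOCF3)2 (10 mol %), 2,2'-(propane-2,2-diyl)bis(4-phenyl-4,5-dihydro-1,3-oxazole) (12 mol %, of the handedness that delivers the 3S ester), p-benzoquinone (1.5 equiv), 27 (1 atm), 28/CH2Cl2 (1:1), −20 → 0 °C
Reagents that add atoms: none
Why: Proposed new method: the ligated divalent palladium binds the 1,1-disubstituted alkene of 26, the terminal hydroperoxide oxygen O2 attacks the internal carbon C3 and closes the 1,2-dioxolane, and the resulting C2–palladium bond, which has no β-hydrogen because C3 is fully substituted, inserts CO and is cleaved by methanol to the ester (C2–C1), after which p-benzoquinone returns zerovalent palladium to the divalent state. The closest known reaction types are the palladium-catalysed alkoxycarbonylative cyclisation of alkenols to cyclic ether acetates, the divalent-palladium cyclisation of unsaturated hydroperoxides to 1,2-dioxanes and the cycloperoxymercuration of methallyl-type hydroperoxides; what is new is the union of a hydroperoxide nucleophile with carbonylative capture. The one ring formed, the dioxolane, closes in the 5-exo-trig, Markovnikov mode; 6-endo attack at C2 would place palladium on a tertiary carbon and is not expected. The new stereocentre C3 is set by the chiral bis(oxazoline) ligand, which differentiates the two alkene faces, because the substrate bias (methyl against CH2R on C5) is small, although it should point the same way, with the CH2–palladium group trans to the larger C5 arm as in 29. Which ligand antipode is matched to the 3S face is to be fixed in a first pair of experiments, and the 3R epimer, a diastereomer, is removed on silica. The step needs chemoselectivity for the methallyl alkene over the C10=C11 alkene and the styrene, which is secured by the tether (only this alkene has the nucleophile at five-ring distance) and by its better binding to palladium. It also needs carbonylation to outrun β-oxygen elimination, which merely returns 26, and low temperature with the quinone present should limit palladium-induced O–O cleavage.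

Step 20
Reactants: 29 methyl 2-[(3S,5R)-3,5-dimethyl-5-[(2R,5E,9E)-2-methyl-10-phenyldeca-5,9-dien-1-yl]-1,2-dioxolan-3-yl]acetate
Product: 30 2-[(3S,5R)-3,5-dimethyl-5-[(2R,5E,9E)-2-methyl-10-phenyldeca-5,9-dien-1-yl]-1,2-dioxolan-3-yl]acetic acid
Conditions: LiOH, THF/H2O (3:1), 0 °C → rt; then 1 M HCl to pH 3
Reagents that add atoms: lithium hydroxide, [Li+].[OH-]
Why: Saponification of the methyl ester and careful acidification; hydroxide attacks the ester carbonyl much faster than it deprotonates C2, and the ring carbons carry no hydrogen, so neither Kornblum–DeLaMare-type fragmentation nor epimerisation is expected.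

## Compound list

1 | tert-butyl acetate | CC(=O)OC(C)(C)C | starting material
2 | cinnamyl bromide, [(1E)-3-bromoprop-1-en-1-yl]benzene | BrC/C=C/c1ccccc1 | starting material
3 | lithium 1-tert-butoxyethen-1-olate (lithium enolate of 1) | [Li+].[O-]C(=C)OC(C)(C)C | intermediate
4 | tert-butyl (4E)-5-phenylpent-4-enoate | CC(C)(C)OC(=O)CC/C=C/c1ccccc1 | intermediate
5 | (4E)-5-phenylpent-4-en-1-ol | OCCC/C=C/c1ccccc1 | intermediate
6 | 1-phenyl-1H-tetrazole-5-thiol | Sc1nnnn1-c1ccccc1 | starting material
7 | 1-phenyl-5-{[(4E)-5-phenylpent-4-en-1-yl]sulfanyl}-1H-tetrazole | C(CC/C=C/c1ccccc1)Sc1nnnn1-c1ccccc1 | intermediate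
8 | 1-phenyl-5-{[(4E)-5-phenylpent-4-en-1-yl]sulfonyl}-1H-tetrazole | O=S(=O)(CCC/C=C/c1ccccc1)c1nnnn1-c1ccccc1 | intermediate
9 | (R)-citronellal, (3R)-3,7-dimethyloct-6-enal | C[C@H](CCC=C(C)C)CC=O | starting material
10 | (4R)-4,8-dimethylnon-7-en-1-yne | C[C@H](CCC=C(C)C)CC#C | intermediate
11 | dimethyl[(1E,4R)-2,4,8-trimethylnona-1,7-dien-1-yl]alumane | C/C(=C\[Al](C)C)C[C@H](C)CCC=C(C)C | intermediate
12 | (2E,5R)-3,5,9-trimethyldeca-2,8-dien-1-ol | C/C(=C\CO)C[C@H](C)CCC=C(C)C | intermediate
13 | [(2S,3S)-3-[(2R)-2,6-dimethylhept-5-en-1-yl]-3-methyloxiran-2-yl]methanol | OC[C@@H]1O[C@@]1(C)C[C@H](C)CCC=C(C)C | intermediate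
14 | (3S,5R)-3,5,9-trimethyldec-8-ene-1,3-diol | C[C@@](O)(CCO)C[C@H](C)CCC=C(C)C | intermediate
15 | (3S,5R)-3-hydroxy-3,5,9-trimethyldec-8-en-1-yl 4-methylbenzenesulfonate | C[C@@](O)(CCOS(=O)(=O)c1ccc(C)cc1)C[C@H](C)CCC=C(C)C | intermediate
16 | (2S)-2-[(2R)-2,6-dimethylhept-5-en-1-yl]-2-methyloxetane | C[C@]1(C[C@H](C)CCC=C(C)C)CCO1 | intermediate
17 | (4R)-4-methyl-5-[(2S)-2-methyloxetan-2-yl]pentanal | C[C@]1(C[C@H](C)CCC=O)CCO1 | intermediate
18 | potassium 5-phenyl-1-[(1-phenyl-1H-tetrazol-5-yl)sulfonyl]pent-4-en-1-ide (metalated 8) | [K+].[CH-](CC/C=C/c1ccccc1)S(=O)(=O)c1nnnn1-c1ccccc1 | intermediate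
19 | (2S)-2-methyl-2-[(2R,5E,9E)-2-methyl-10-phenyldeca-5,9-dien-1-yl]oxetane | C[C@]1(C[C@H](C)CC/C=C/CC/C=C/c2ccccc2)CCO1 | intermediate
20 | (3R,5R,8E,12E)-3-hydroperoxy-3,5-dimethyl-13-phenyltrideca-8,12-dien-1-ol | C[C@](OO)(CCO)C[C@H](C)CC/C=C/CC/C=C/c1ccccc1 | intermediate
21 | (3R,5R,8E,12E)-3-[(2-methoxypropan-2-yl)peroxy]-3,5-dimethyl-13-phenyltrideca-8,12-dien-1-ol | C[C@](OOC(C)(C)OC)(CCO)C[C@H](C)CC/C=C/CC/C=C/c1ccccc1 | intermediate
22 | (3R,5R,8E,12E)-3-[(2-methoxypropan-2-yl)peroxy]-3,5-dimethyl-13-phenyltrideca-8,12-dienal | C[C@](OOC(C)(C)OC)(CC=O)C[C@H](C)CC/C=C/CC/C=C/c1ccccc1 | intermediate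
23 | (2RS,4R,6R,9E,13E)-4-[(2-methoxypropan-2-yl)peroxy]-4,6-dimethyl-14-phenyltetradeca-9,13-dien-2-ol | CC(O)C[C@](C)(OOC(C)(C)OC)C[C@H](C)CC/C=C/CC/C=C/c1ccccc1 | intermediate
24 | (4R,6R,9E,13E)-4-[(2-methoxypropan-2-yl)peroxy]-4,6-dimethyl-14-phenyltetradeca-9,13-dien-2-one | CC(=O)C[C@](C)(OOC(C)(C)OC)C[C@H](C)CC/C=C/CC/C=C/c1ccccc1 | intermediate
25 | (4R,6R,9E,13E)-4-[(2-methoxypropan-2-yl)peroxy]-2,4,6-trimethyl-14-phenyltetradeca-1,9,13-triene | C=C(C)C[C@](C)(OOC(C)(C)OC)C[C@H](C)CC/C=C/CC/C=C/c1ccccc1 | intermediate
26 | (4R,6R,9E,13E)-4-hydroperoxy-2,4,6-trimethyl-14-phenyltetradeca-1,9,13-triene | C=C(C)C[C@](C)(OO)C[C@H](C)CC/C=C/CC/C=C/c1ccccc1 | intermediate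
27 | carbon monoxide | [C-]#[O+] | starting material
28 | methanol | CO | starting material
29 | methyl 2-[(3S,5R)-3,5-dimethyl-5-[(2R,5E,9E)-2-methyl-10-phenyldeca-5,9-dien-1-yl]-1,2-dioxolan-3-yl]acetate | C[C@H](CC/C=C/CC/C=C/c1ccccc1)C[C@]1(C)C[C@@](C)(CC(=O)OC)OO1 | intermediate
30 | 2-[(3S,5R)-3,5-dimethyl-5-[(2R,5E,9E)-2-methyl-10-phenyldeca-5,9-dien-1-yl]-1,2-dioxolan-3-yl]acetic acid | C[C@H](CC/C=C/CC/C=C/c1ccccc1)C[C@]1(C)C[C@@](C)(CC(=O)O)OO1 | target

## Step count and least certain steps

Total step count: 20. Longest linear sequence: 16 steps (steps 5 to 20, from 9); the sulfone branch (steps 1 to 4) joins at step 11.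

**Step 19 (key step, proposed new method).** Four things may go wrong: reversal by β-oxygen elimination may outpace CO insertion; palladium may cleave the O–O bond of the hydroperoxide; oxidative methoxycarbonylation may occur at the styrene; and face discrimination at C3 may be weak. The fallback uses known chemistry, sets out from ketone 24 and returns at ester 29.
- Aqueous acetic acid removes the peroxyketal, and the β-hydroperoxy ketone closes spontaneously to the peroxyhemiketal (3RS,5R)-3,5-dimethyl-5-[(2R,5E,9E)-2-methyl-10-phenyldeca-5,9-dien-1-yl]-1,2-dioxolan-3-ol F1.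
- Acid-catalysed exchange in methanol (pyridinium p-toluenesulfonate) gives (3RS,5R)-3-methoxy-3,5-dimethyl-5-[(2R,5E,9E)-2-methyl-10-phenyldeca-5,9-dien-1-yl]-1,2-dioxolane F2.
- Me3SiOTf (or TiCl4) in CH2Cl2 at −78 °C ionises F2 to the C3 peroxycarbenium ion, which is trapped by 1-methoxy-1-(trimethylsilyloxy)ethene to give 29 and its 3R epimer. The nucleophile is expected to approach anti to the larger C5 arm, and the epimers are separated on silica.

This replaces catalyst control at C3 by substrate control and CO by a two-carbon ketene acetal, but each operation is of a known type.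

**Step 17.** The ylide may act as a base: enolisation of the β-peroxy ketone toward C4 would be followed by expulsion of the peroxide oxygen from C5. The fallback goes from 24 to 25 by a Peterson olefination. The weakly basic organocerium reagent from Me3SiCH2Li and CeCl3 adds at −78 °C to give the β-hydroxysilane (2RS,4R,6R,9E,13E)-4-[(2-methoxypropan-2-yl)peroxy]-2,4,6-trimethyl-14-phenyl-1-(trimethylsilyl)tetradeca-9,13-dien-2-ol F3. KH in THF at 0 °C then effects syn elimination to 25.

**Step 15.** The Grignard reagent may attack an oxygen of the peroxyketal (O–O cleavage) or deprotonate C4, the carbon α to the aldehyde, which again expels the peroxide from C5. The fallback goes from 22 directly to 24 by the Buchner–Curtius–Schlotterbeck homologation. Diazomethane in Et2O at 0 °C adds to the aldehyde, and the betaine loses nitrogen with a 1,2-hydride shift to give the methyl ketone. The reagent is neither basic nor reactive toward dialkyl peroxides, steps 15 and 16 are bypassed, and no new compound arises (F0).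

**Step 11.** E selectivity in the addition and elimination sequence may be incomplete, leaving a Z isomer that is hard to remove and would travel to 30. The fallback goes from 17 to 19 and fixes the geometry by syn hydrometalation instead of by an elimination.
- Ohira–Bestmann homologation of 17 gives (2S)-2-methyl-2-[(2R)-2-methylhex-5-yn-1-yl]oxetane F4.
- Hydrozirconation with (C5H5)2Zr(H)Cl and iodinolysis give (2S)-2-[(2R,5E)-6-iodo-2-methylhex-5-en-1-yl]-2-methyloxetane F5 as the E isomer only.
- Hydroboration of commercial (E)-buta-1,3-dien-1-ylbenzene at its terminal double bond with 9-borabicyclo[3.3.1]nonane gives 9-[(3E)-4-phenylbut-3-en-1-yl]-9-borabicyclo[3.3.1]nonane F6.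
- A B-alkyl Suzuki–Miyaura coupling of F5 with F6 (PdCl2(dppf), Cs2CO3, DMF/THF/H2O, rt) forms the C11–C12 bond with retention and gives 19.

## Further compounds

F1 | step 19 | (3RS,5R)-3,5-dimethyl-5-[(2R,5E,9E)-2-methyl-10-phenyldeca-5,9-dien-1-yl]-1,2-dioxolan-3-ol | C[C@H](CC/C=C/CC/C=C/c1ccccc1)C[C@]1(C)CC(C)(O)OO1
F2 | step 19 | (3RS,5R)-3-methoxy-3,5-dimethyl-5-[(2R,5E,9E)-2-methyl-10-phenyldeca-5,9-dien-1-yl]-1,2-dioxolane | C[C@H](CC/C=C/CC/C=C/c1ccccc1)C[C@]1(C)CC(C)(OC)OO1
F3 | step 17 | (2RS,4R,6R,9E,13E)-4-[(2-methoxypropan-2-yl)peroxy]-2,4,6-trimethyl-14-phenyl-1-(trimethylsilyl)tetradeca-9,13-dien-2-ol | C[Si](C)(C)CC(C)(O)C[C@](C)(OOC(C)(C)OC)C[C@H](C)CC/C=C/CC/C=C/c1ccccc1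
F0 | step 15 | none | none
F4 | step 11 | (2S)-2-methyl-2-[(2R)-2-methylhex-5-yn-1-yl]oxetane | C[C@]1(C[C@H](C)CCC#C)CCO1
F5 | step 11 | (2S)-2-[(2R,5E)-6-iodo-2-methylhex-5-en-1-yl]-2-methyloxetane | C[C@]1(C[C@H](C)CC/C=C/I)CCO1
F6 | step 11 | 9-[(3E)-4-phenylbut-3-en-1-yl]-9-borabicyclo[3.3.1]nonane | C(C/C=C/c1ccccc1)B1C2CCCC1CCC2
A1 | alternative 1 | 2-[(3R,5R)-5-[(2R)-5-{[tert-butyl(diphenyl)silyl]oxy}-2-methylpentyl]-3,5-dimethyl-1,2-dioxolan-3-yl]ethyl benzoate | C[C@H](CCCO[Si](c1ccccc1)(c1ccccc1)C(C)(C)C)C[C@]1(C)C[C@@](C)(CCOC(=O)c2ccccc2)OO1
A2 | alternative 1 | 3-methoxy-3-[(triethylsilyl)peroxy]butyl benzoate | CC(OC)(OO[Si](CC)(CC)CC)CCOC(=O)c1ccccc1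
A3 | alternative 1 | tert-butyl{[(4R)-4,6-dimethylhept-6-en-1-yl]oxy}diphenylsilane | C=C(C)C[C@H](C)CCCO[Si](c1ccccc1)(c1ccccc1)C(C)(C)C
A4 | alternative 2 | (3E,6R,9E,13E)-4,6-dimethyl-14-phenyltetradeca-3,9,13-trien-2-one | CC(=O)/C=C(\C)C[C@H](C)CC/C=C/CC/C=C/c1ccccc1
A5 | alternative 2 | (3RS,5R)-3,5-dimethyl-5-[(2R,5E,9E)-2-methyl-10-phenyldeca-5,9-dien-1-yl]-1,2-dioxolan-3-ol | C[C@H](CC/C=C/CC/C=C/c1ccccc1)C[C@]1(C)CC(C)(O)OO1
A6 | alternative 3 | methyl 2-[(3S,5R)-5-[(2R)-5-{[tert-butyl(diphenyl)silyl]oxy}-2-methylpentyl]-3,5-dimethyl-1,2-dioxolan-3-yl]acetate | C[C@H](CCCO[Si](c1ccccc1)(c1ccccc1)C(C)(C)C)C[C@]1(C)C[C@@](C)(CC(=O)OC)OO1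
A7 | alternative 3 | tert-butyl{[(4R)-6-methoxy-4-methyl-6-[(triethylsilyl)peroxy]heptyl]oxy}diphenylsilane | CC(OC)(OO[Si](CC)(CC)CC)C[C@H](C)CCCO[Si](c1ccccc1)(c1ccccc1)C(C)(C)C
A8 | alternative 3 | methyl 3-methylbut-3-enoate | C=C(C)CC(=O)OC
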